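Atoms are numbered as in carotenoids: C1 carries the two methyl groups, C3 the hydroxyl, C5 the methyl group and the ring oxygen O1, C6=C7 is the ring alkene, C8 the O-bearing CH, C9 to C8' the chain.

## The problem

Target 24 is (3R,5R,8R)-5,8-epoxy-3-hydroxy-5,8-dihydro-8'-apo-β-caroten-8'-al. Its head is a cyclohexane fused through C5–C6 to a 2,5-dihydrofuran, with C6=C7 inside the five-membered ring and exocyclic to the six-membered one; an all-E heptaene ending in the C8' formyl group hangs from C8. C6 is flanked by two fully substituted carbons (C1 and C5), so the carbocycle is not open to stepwise enolate chemistry. Three stereocentres must be set: C8, C5 (methyl trans to C9 across the oxolene) and C3 (hydroxyl cis to O1, equatorial). C8 can be fixed by a catalyst in an open-chain precursor; C8 can bias C5 only weakly, because the two lie 1,3 across a nearly flat ring; C5 then steers C3 firmly through its axial methyl group. The doubly allylic C8–O1 bond is ionised by acid, a C3 ketone on the way is a β-alkoxy ketone that can lose O1 by E1cB elimination, and the polyene aldehyde suffers from acid, base, light and oxidants, so the chain must come late and the formyl group last. The feature that invites a two-ring cycloaddition is C6: it is shared by both rings and keeps a double bond exocyclic to the carbocycle, as the central carbon of an allene does when its distal bond acts as dienophile, while O1 and the C3 oxygen stand 1,3 like the donors of a 1-alkoxy-3-silyloxy diene C5=C4–C3=C2.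

## Retrosynthesis

**C8' oxidation level (24 ⇒ 23 ⇒ 22).** No skeletal bond is cut. The formyl group of 24 is traced back through allylic alcohol 23 to the ethyl ester of 22, whose C3 hydroxyl is a benzoate. A free polyenal during chain assembly would make the coupling partner a dialdehyde with two nearly equal ends; the ester keeps C8' inert, and one hydride step removes both acyl groups. The forward steps must reduce and oxidise without acid.

**C11=C12 (22 ⇒ 18 + 21).** The chain is cut between C15 phosphonium salt 18 and C15 aldehyde 21 (Wittig). A cut at C9=C10 would put a methyl ketone next to C8 (epimerisable, poor E/Z control); cuts further out would make the sensitive head the larger partner. Compound 21 has no stereocentre. The reaction must form the ylide of 18 without opening the oxolene and must end all-E.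

**C12'=C11' (21 ⇒ 19 + 20).** A Horner–Wadsworth–Emmons cut reduces 21 to the symmetrical C10 dialdehyde 19 and the C5 phosphonate 20. Doing this on the cheap side keeps the head group out of a mono-olefination of a dialdehyde. The forward step needs only 19 in excess.

**C11–P and C3 (18 ⇒ 16 ⇒ 15 ⇒ 14 ⇒ 13).** The phosphonium group comes from allylic alcohol 16 by a non-acidic bromination, and 16 from silyl ether 15. The equatorial C3 benzoate of 15 comes from axial alcohol 14 by Mitsunobu inversion, so inversion and protection are one step. Alcohol 14 comes from ketone 13 by hydride attack from the only open (equatorial) side. Reduction cannot give the equatorial alcohol directly, because the axial methyl groups at C1 and C5 block the axial path.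

**C5–C6 and C1–C2 (13 ⇒ 12 ⇒ 11).** Ketone 13 is the hydrolysis product of silyl enol ether 12, and 12 is cut across both rings into the open-chain allenyl dienyl ether 11. Cutting only O1–C8 or only O1–C5 would leave the cyclohexane, with its two quaternary carbons, to be built separately. The double cut removes both rings, both quaternary carbons and one stereocentre, and leaves C8 as the only stereocentre. The forward reaction must use the distal allene bond, must outrun sigmatropic shifts of the dienyl ether, and must let C8 choose the diene face.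

**O1–C5 and the enol silane (11 ⇒ 9 ⇒ 7 + 8).** Diene 11 is the kinetic silyl enol ether of β-alkoxy enone 9, and 9 is cut at O1–C5 into carbinol 7 and ynone 8 (conjugate addition). O-alkylation with an activated C8 electrophile would risk SN2' scrambling and loss of C8. The addition must give the E enone (O1 trans to C3), and enolisation must occur at the acetyl methyl group.

**Allene and C11 (7 ⇒ 6 ⇒ 4).** Carbinol 7 is the primary silyl ether of diol 6, which comes from propargylic alcohol 4 by one hydride operation: ester reduction at C11 and SN2' delivery of hydride to C7 with loss of the tertiary acetal oxygen. Bringing the allene in ready-made as a nucleophile would give a racemic carbinol and an allenyl-versus-propargyl regiochemistry question. C8 must not be touched.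

**C7–C8 (4 ⇒ 2 + 3; 2 ⇒ 1).** Alcohol 4 is cut at C7–C8 into alkyne 2 and aldehyde 3, a catalytic asymmetric alkynylation that sets C8. Setting C8 by reduction would need a C8 ketone between two unsaturated groups, which a catalyst distinguishes poorly. Aldehyde 3 already holds the E C9=C10 bond; 2 is the acetal of alcohol 1.

## Roads not taken

**Alternative 1:** Only O1–C8 is cut. A monovalent gold catalyst (for example Ph3PAuCl/AgBF4) would activate C7=C8 of allenol A1; the tertiary C5 hydroxyl adds to C8 in a 5-endo sense and protodeauration gives diacetate A2.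
- Merits: cycloisomerisation of α-hydroxyallenes to 2,5-dihydrofurans is well established and transfers the allene axis to C8 stereospecifically. C3 and C5 are in place before the ring closes, and a hydroxyl-directed epoxidation would put the C5 oxygen cis to the C3 oxygen, as this target needs.
- Weak points: A1 needs a long linear build. The carbocycle with C3 and C5 must be made first, then an alkyne joined, an epoxide placed on the right face, and the allene axis set by an anti SN2' hydride opening. Each step must be selective, and the gold step forms no C–C bond.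
- Comparison: this road is better in C8 control and in key-step precedent. The chosen plan offers a six-step open-chain precursor and a single step that makes both rings and both quaternary carbons; it pays with weaker control of C5.

**Alternative 2:** C1–C6 and the O1–C8 acyl bond are cut. Hydrogen-atom transfer (Fe(acac)3/PhSiH3) to the trisubstituted alkene of A3 would give a tertiary C1 radical that adds 6-exo-dig to C6 of the ynoate; the reduced (Z)-alkylidene ester lactonises with the C5 hydroxyl to give A4.
- Merits: a tertiary radical suits the quaternary C1. C3 and C5 are set in an open chain by reliable carbonyl additions, so no reduction–inversion pair is needed at C3, and the lactone is reached in few steps.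
- Weak points: in A4, C8 is a carbonyl. The chain and the C8 hydrogen would still have to be added by alkenyl-metal addition and reductive removal of the lactol hydroxyl through an oxocarbenium ion conjugated to two alkenes. That means acid at the most sensitive position and uncertain 1,3-induction from C5. Lactonisation also depends on the vinyl radical giving the Z ester.
- Comparison: this road is better at C3 and C5. The chosen plan fixes C8 first by catalysis, carries the side chain through the ring-forming step and needs no late cation at C8.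

**Alternative 3:** Only O1–C5 is cut. Cu(hfacac)2, a divalent copper Lewis acid, would open the allylic C7–O bond of vinyl oxirane A5; the oxygen, still on C8, closes on C5 to give enoate A6.
- Merits: C8 is carried unchanged from an epoxide, the carbon skeleton is the familiar ionylidene one, and the ester is a ready handle for the chain.
- Weak points: the new bond must form at a fully substituted ring carbon, where 1,2-hydride shift (Meinwald rearrangement) and elimination to trienes compete. C5 is decided only by how the allyl intermediate folds relative to C8 and the remote C3 substituent. A5 needs a regio- and enantioselective epoxidation of one of three alkenes.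
- Comparison: control of C5 is no stronger than in the chosen plan, and the carbocycle with C3 still has to be made. The chosen plan builds the carbocycle in the same step that creates C5 and keeps a correction path through the C3 ketone.

Key step: step 7

**Remarks before the steps:**
- (R,R)-ProPhenol is taken to deliver the alkynyl group to the Re face of the formyl group of 3; if the opposite carbinol forms, the (S,S) ligand is used.
- Dialdehyde 19 and phosphonate 20 are treated as purchasable.
- Compounds 2, 4 and 5 are mixtures at the acetal carbon, which is lost in step 3.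

## Steps

Step 1
Reactants: 1 2-methylbut-3-yn-2-ol
Product: 2 2-[(2-methylbut-3-yn-2-yl)oxy]tetrahydro-2H-pyran
Conditions: 3,4-dihydro-2H-pyran, PPTS (5 mol %), CH2Cl2, 0 °C → rt
Reagents that add atoms: 3,4-dihydro-2H-pyran, C1=COCCC1
Why: Acid-catalysed addition of the tertiary alcohol to the enol ether (tetrahydropyranyl acetal formation); the acetal oxygen is the leaving group of step 3.

Step 2
Reactants: 2 2-[(2-methylbut-3-yn-2-yl)oxy]tetrahydro-2H-pyran; 3 ethyl (2E)-3-methyl-4-oxobut-2-enoate
Product: 4 ethyl (2E,4S)-4-hydroxy-3,7-dimethyl-7-(tetrahydro-2H-pyran-2-yloxy)oct-2-en-5-ynoate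
Conditions: (R,R)-ProPhenol (10 mol %), Me2Zn, Ph3P=O (20 mol %), toluene, 4 °C
Reagents that add atoms: none
Why: Catalytic asymmetric alkynylation of an aldehyde by a zinc alkynylide on the dinuclear zinc–ProPhenol complex, a reaction known for α-substituted enals; Re-face delivery sets C8 as (S) in 4, the same spatial arrangement that is named (R) once the alkyne has become the allene. The non-enolisable aldehyde and the ester tolerate Me2Zn.

Step 3
Reactants: 4 ethyl (2E,4S)-4-hydroxy-3,7-dimethyl-7-(tetrahydro-2H-pyran-2-yloxy)oct-2-en-5-ynoate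
Product: 6 (2E,4R)-3,7-dimethylocta-2,5,6-triene-1,4-diol, via propargylic diol 5 (not isolated)
Conditions: LiAlH4, THF, 0 °C → 40 °C; aq. potassium sodium tartrate (KNaC4H4O6)
Reagents that add atoms: none
Why: LiAlH4 reduces the β,β-disubstituted enoate to the allylic alcohol, then the C8 alkoxyaluminate delivers hydride to C7 and the vinylalanate expels the tertiary acetal oxygen in an SN2' sense (hydride reduction of 4-alkoxyalk-2-yn-1-ols to α-allenic alcohols). C8 is not involved; the reaction is stopped when 5 is consumed, to avoid reduction of the allene.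

Step 4
Reactants: 6 (2E,4R)-3,7-dimethylocta-2,5,6-triene-1,4-diol
Product: 7 (2E,4R)-3,7-dimethyl-1-[(triisopropylsilyl)oxy]octa-2,5,6-trien-4-ol
Conditions: TIPSCl, imidazole, CH2Cl2, 0 °C
Reagents that add atoms: chlorotriisopropylsilane, CC(C)[Si](Cl)(C(C)C)C(C)C
Why: Selective silylation of the primary allylic hydroxyl by a bulky chlorosilane; the secondary carbinol between the allene and the 2-substituted alkene reacts far more slowly.

Step 5
Reactants: 7 (2E,4R)-3,7-dimethyl-1-[(triisopropylsilyl)oxy]octa-2,5,6-trien-4-ol; 8 pent-3-yn-2-one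
Product: 9 (3E)-4-({(2E,4R)-3,7-dimethyl-1-[(triisopropylsilyl)oxy]octa-2,5,6-trien-4-yl}oxy)pent-3-en-2-one
Conditions: PMe3 (20 mol %), CH2Cl2, 0 °C → rt
Reagents that add atoms: none
Why: Phosphine-catalysed oxa-Michael addition of an alcohol to an ynone (the phosphonium enolate acts as base, the alkoxide adds at the β-carbon); it forms O1–C5 as the favoured (E)-β-alkoxy enone under neutral conditions that leave the allene and C8 alone.

Step 6
Reactants: 9 (3E)-4-({(2E,4R)-3,7-dimethyl-1-[(triisopropylsilyl)oxy]octa-2,5,6-trien-4-yl}oxy)pent-3-en-2-one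
Product: 11 tert-butyl{[(3E)-4-({(2E,4R)-3,7-dimethyl-1-[(triisopropylsilyl)oxy]octa-2,5,6-trien-4-yl}oxy)penta-1,3-dien-2-yl]oxy}dimethylsilane, via lithium dienolate 10 (not isolated)
Conditions: LiN(i-Pr)2, THF, −78 °C; then TBSCl, DMPU, −78 → 0 °C
Reagents that add atoms: tert-butylchlorodimethylsilane, CC(C)(C)[Si](C)(C)Cl
Why: Kinetic deprotonation of the vinylogous ester at the acetyl methyl group (cross-conjugated enolate) and O-silylation give the 2-silyloxy diene; the amide base at −78 °C avoids deprotonation at the C5 methyl group and at the much less acidic C8–H.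

Step 7
Reactants: 11 tert-butyl{[(3E)-4-({(2E,4R)-3,7-dimethyl-1-[(triisopropylsilyl)oxy]octa-2,5,6-trien-4-yl}oxy)penta-1,3-dien-2-yl]oxy}dimethylsilane
Product: 12 tert-butyl(dimethyl){[(2R,7aR)-4,4,7a-trimethyl-2-{(2E)-4-[(triisopropylsilyl)oxy]but-2-en-2-yl}-2,4,5,7a-tetrahydro-1-benzofuran-6-yl]oxy}silane
Conditions: CH2Cl2 (0.02 M), Et3N (5 mol %), BHT, 12 kbar, 50 °C
Reagents that add atoms: none
Why: Concerted suprafacial intramolecular Diels–Alder reaction: the diene C5=C4–C3=C2 adds across the distal C6=C1 bond of the allene and forms C5–C6 and C1–C2. The closest known reactions are the thermal intramolecular cycloadditions of dienes, furans and even aryl rings to the distal π bond of an allene held by a two-atom link (allenyl ethers, allenecarboxanilides), which also tolerate a dimethyl-substituted allene terminus. The cyclohexene is the six-membered ring of the [4+2] addition itself (C2–C5 plus C6 and C1); the 2,5-dihydrofuran closes through the C5–C6 bond in the plane of the O1–C8–C7 link onto the sp carbon C6, so that C6=C7 ends up inside the five-membered ring, and the proximal bond cannot compete because it would have to close a four-membered ring. C5 is the only new stereocentre (C1 bears two methyl groups) and is set by the diene face that C8 exposes: the inside (Z) methyl group of the diene swings toward the tether as C5 pyramidalises, so the transition state with C9 on the opposite side, next to C4, should be preferred and should turn (8R) into (5R), though the bias is expected to be modest. C6 carries no substituent, so the inside methyl group meets the least possible hindrance, and the 3-silyloxy group destabilises the s-trans diene through strain with that methyl group. Pressure replaces heat because the cycloaddition has a far more negative activation volume than the competing [3,3] shift of the allyl and allenylmethyl dienyl ether or the 1,5-hydrogen shift from the Z-methyl group; Et3N and BHT protect the silyl enol ether and the diene.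

Step 8
Reactants: 12 tert-butyl(dimethyl){[(2R,7aR)-4,4,7a-trimethyl-2-{(2E)-4-[(triisopropylsilyl)oxy]but-2-en-2-yl}-2,4,5,7a-tetrahydro-1-benzofuran-6-yl]oxy}silane
Product: 13 (2R,7aR)-4,4,7a-trimethyl-2-{(2E)-4-[(triisopropylsilyl)oxy]but-2-en-2-yl}-4,5,7,7a-tetrahydro-1-benzofuran-6(2H)-one
Conditions: AcOH/THF/H2O (3:1:1), 0 °C → rt
Reagents that add atoms: none
Why: Mild acid hydrolysis of a silyl enol ether (protonation at C4, loss of silanol); weak aqueous acid avoids both ionisation of the C8–O1 bond and the base-induced E1cB loss of O1 from the β-alkoxy ketone, and the primary triisopropylsilyl ether survives.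

Step 9
Reactants: 13 (2R,7aR)-4,4,7a-trimethyl-2-{(2E)-4-[(triisopropylsilyl)oxy]but-2-en-2-yl}-4,5,7,7a-tetrahydro-1-benzofuran-6(2H)-one
Product: 14 (2R,6S,7aR)-4,4,7a-trimethyl-2-{(2E)-4-[(triisopropylsilyl)oxy]but-2-en-2-yl}-2,4,5,6,7,7a-hexahydro-1-benzofuran-6-ol
Conditions: LiBH(s-Bu)3, THF, −78 °C
Reagents that add atoms: none
Why: Bulky-hydride reduction of a cyclohexanone: the axial methyl groups at C1 and C5 close the axial path, so hydride enters equatorially and gives the axial alcohol cis to the C5 methyl group; −78 °C suppresses enolisation and ring opening.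

Step 10
Reactants: 14 (2R,6S,7aR)-4,4,7a-trimethyl-2-{(2E)-4-[(triisopropylsilyl)oxy]but-2-en-2-yl}-2,4,5,6,7,7a-hexahydro-1-benzofuran-6-ol
Product: 15 (2R,6R,7aR)-4,4,7a-trimethyl-2-{(2E)-4-[(triisopropylsilyl)oxy]but-2-en-2-yl}-2,4,5,6,7,7a-hexahydro-1-benzofuran-6-yl benzoate
Conditions: PhCO2H, PPh3, diisopropyl azodicarboxylate, toluene, 0 °C → rt
Reagents that add atoms: benzoic acid, OC(=O)c1ccccc1
Why: Mitsunobu reaction: the axial alkoxyphosphonium ion is displaced by benzoate with inversion from the open equatorial side, giving the equatorial (3R) ester, which also protects C3 through steps 11 to 14.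

Step 11
Reactants: 15 (2R,6R,7aR)-4,4,7a-trimethyl-2-{(2E)-4-[(triisopropylsilyl)oxy]but-2-en-2-yl}-2,4,5,6,7,7a-hexahydro-1-benzofuran-6-yl benzoate
Product: 16 (2R,6R,7aR)-2-[(2E)-4-hydroxybut-2-en-2-yl]-4,4,7a-trimethyl-2,4,5,6,7,7a-hexahydro-1-benzofuran-6-yl benzoate
Conditions: Bu4NF, THF, 0 °C
Reagents that add atoms: none
Why: Fluoride cleavage of the primary silyl ether; the benzoate and the dihydrofuran are stable to these conditions.

Step 12
Reactants: 16 (2R,6R,7aR)-2-[(2E)-4-hydroxybut-2-en-2-yl]-4,4,7a-trimethyl-2,4,5,6,7,7a-hexahydro-1-benzofuran-6-yl benzoate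
Product: 18 {(2E)-3-[(2R,6R,7aR)-6-(benzoyloxy)-4,4,7a-trimethyl-2,4,5,6,7,7a-hexahydro-1-benzofuran-2-yl]but-2-en-1-yl}triphenylphosphonium bromide, via allylic bromide 17 (not isolated)
Conditions: CBr4, PPh3, 2,6-lutidine, CH2Cl2, −20 °C; then PPh3, MeCN, rt
Reagents that add atoms: carbon tetrabromide, BrC(Br)(Br)Br; triphenylphosphine, c1ccc(cc1)P(c1ccccc1)c1ccccc1
Why: Appel bromination of the primary allylic alcohol under buffered conditions, then SN2 quaternisation of PPh3 by the allylic bromide in the same flask; the usual acidic route with PPh3·HBr is avoided because it could ionise the C8–O1 bond.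

Step 13
Reactants: 19 (2E,4E,6E)-2,7-dimethylocta-2,4,6-trienedial; 20 ethyl (2E)-4-(diethoxyphosphoryl)-2-methylbut-2-enoate
Product: 21 ethyl (2E,4E,6E,8E,10E)-2,6,11-trimethyl-12-oxododeca-2,4,6,8,10-pentaenoate
Conditions: NaH, THF, 0 °C; 19 in excess (2.5 equiv)
Reagents that add atoms: none
Why: Horner–Wadsworth–Emmons olefination of one formyl group of the symmetrical dialdehyde by the stabilised phosphonate anion; it should give the E C12'=C11' bond, and the excess of 19 limits double olefination.

Step 14
Reactants: 18 {(2E)-3-[(2R,6R,7aR)-6-(benzoyloxy)-4,4,7a-trimethyl-2,4,5,6,7,7a-hexahydro-1-benzofuran-2-yl]but-2-en-1-yl}triphenylphosphonium bromide; 21 ethyl (2E,4E,6E,8E,10E)-2,6,11-trimethyl-12-oxododeca-2,4,6,8,10-pentaenoate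
Product: 22 ethyl (2E,4E,6E,8E,10E,12E,14E)-15-[(2R,6R,7aR)-6-(benzoyloxy)-4,4,7a-trimethyl-2,4,5,6,7,7a-hexahydro-1-benzofuran-2-yl]-2,6,11-trimethylhexadeca-2,4,6,8,10,12,14-heptaenoate
Conditions: 1,2-epoxybutane/EtOH, reflux; then n-heptane, 90 °C, dark
Reagents that add atoms: none
Why: Wittig olefination under neutral conditions: the epoxide takes up HBr and releases the allylic ylide at low concentration, which forms C11=C12 with the aldehyde and leaves both esters alone; heating then equilibrates the hindered 11Z isomer to all-E.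

Step 15
Reactants: 22 ethyl (2E,4E,6E,8E,10E,12E,14E)-15-[(2R,6R,7aR)-6-(benzoyloxy)-4,4,7a-trimethyl-2,4,5,6,7,7a-hexahydro-1-benzofuran-2-yl]-2,6,11-trimethylhexadeca-2,4,6,8,10,12,14-heptaenoate
Product: 23 (2R,6R,7aR)-2-[(2E,4E,6E,8E,10E,12E,14E)-16-hydroxy-6,11,15-trimethylhexadeca-2,4,6,8,10,12,14-heptaen-2-yl]-4,4,7a-trimethyl-2,4,5,6,7,7a-hexahydro-1-benzofuran-6-ol
Conditions: i-Bu2AlH, CH2Cl2, −78 → −40 °C; aq. potassium sodium tartrate (KNaC4H4O6)
Reagents that add atoms: none
Why: Aluminium hydride reduction of the conjugated ethyl ester to the allylic alcohol, with reductive cleavage of the benzoate in the same operation; low temperature keeps the reduction 1,2 on the polyene ester.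

Step 16
Reactants: 23 (2R,6R,7aR)-2-[(2E,4E,6E,8E,10E,12E,14E)-16-hydroxy-6,11,15-trimethylhexadeca-2,4,6,8,10,12,14-heptaen-2-yl]-4,4,7a-trimethyl-2,4,5,6,7,7a-hexahydro-1-benzofuran-6-ol
Product: 24 (2E,4E,6E,8E,10E,12E,14E)-15-[(2R,6R,7aR)-6-hydroxy-4,4,7a-trimethyl-2,4,5,6,7,7a-hexahydro-1-benzofuran-2-yl]-2,6,11-trimethylhexadeca-2,4,6,8,10,12,14-heptaenal
Conditions: MnO2 (activated), CH2Cl2, rt, dark
Reagents that add atoms: none
Why: Selective oxidation of the polyene-conjugated primary allylic alcohol by manganese dioxide; the saturated secondary C3 hydroxyl is not oxidised, and the neutral heterogeneous conditions spare the acid-labile 5,8-epoxide.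

## Compound list

1 | 2-methylbut-3-yn-2-ol | CC(C)(O)C#C | starting material
2 | 2-[(2-methylbut-3-yn-2-yl)oxy]tetrahydro-2H-pyran (racemic) | CC(C)(OC1CCCCO1)C#C | intermediate
3 | ethyl (2E)-3-methyl-4-oxobut-2-enoate | CCOC(=O)/C=C(\C)C=O | starting material
4 | ethyl (2E,4S)-4-hydroxy-3,7-dimethyl-7-(tetrahydro-2H-pyran-2-yloxy)oct-2-en-5-ynoate (both epimers at the acetal carbon) | CCOC(=O)/C=C(\C)[C@H](O)C#CC(C)(C)OC1CCCCO1 | intermediate
5 | (2E,4S)-3,7-dimethyl-7-(tetrahydro-2H-pyran-2-yloxy)oct-2-en-5-yne-1,4-diol (present as its aluminate, not isolated) | OC/C=C(\C)[C@H](O)C#CC(C)(C)OC1CCCCO1 | intermediate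
6 | (2E,4R)-3,7-dimethylocta-2,5,6-triene-1,4-diol | OC/C=C(\C)[C@H](O)C=C=C(C)C | intermediate
7 | (2E,4R)-3,7-dimethyl-1-[(triisopropylsilyl)oxy]octa-2,5,6-trien-4-ol | CC(C)[Si](C(C)C)(C(C)C)OC/C=C(\C)[C@H](O)C=C=C(C)C | intermediate
8 | pent-3-yn-2-one | CC#CC(C)=O | starting material
9 | (3E)-4-({(2E,4R)-3,7-dimethyl-1-[(triisopropylsilyl)oxy]octa-2,5,6-trien-4-yl}oxy)pent-3-en-2-one | CC(C)[Si](C(C)C)(C(C)C)OC/C=C(\C)[C@H](O/C(C)=C/C(C)=O)C=C=C(C)C | intermediate
10 | lithium (3E)-4-({(2E,4R)-3,7-dimethyl-1-[(triisopropylsilyl)oxy]octa-2,5,6-trien-4-yl}oxy)penta-1,3-dien-2-olate (not isolated) | CC(C)[Si](C(C)C)(C(C)C)OC/C=C(\C)[C@H](O/C(C)=C/C(=C)[O-])C=C=C(C)C.[Li+] | intermediate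
11 | tert-butyl{[(3E)-4-({(2E,4R)-3,7-dimethyl-1-[(triisopropylsilyl)oxy]octa-2,5,6-trien-4-yl}oxy)penta-1,3-dien-2-yl]oxy}dimethylsilane | CC(C)[Si](C(C)C)(C(C)C)OC/C=C(\C)[C@H](O/C(C)=C/C(=C)O[Si](C)(C)C(C)(C)C)C=C=C(C)C | intermediate
12 | tert-butyl(dimethyl){[(2R,7aR)-4,4,7a-trimethyl-2-{(2E)-4-[(triisopropylsilyl)oxy]but-2-en-2-yl}-2,4,5,7a-tetrahydro-1-benzofuran-6-yl]oxy}silane | CC(C)[Si](C(C)C)(C(C)C)OC/C=C(\C)[C@H]1C=C2C(C)(C)CC(O[Si](C)(C)C(C)(C)C)=C[C@@]2(C)O1 | intermediate
13 | (2R,7aR)-4,4,7a-trimethyl-2-{(2E)-4-[(triisopropylsilyl)oxy]but-2-en-2-yl}-4,5,7,7a-tetrahydro-1-benzofuran-6(2H)-one | CC(C)[Si](C(C)C)(C(C)C)OC/C=C(\C)[C@H]1C=C2C(C)(C)CC(=O)C[C@@]2(C)O1 | intermediate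
14 | (2R,6S,7aR)-4,4,7a-trimethyl-2-{(2E)-4-[(triisopropylsilyl)oxy]but-2-en-2-yl}-2,4,5,6,7,7a-hexahydro-1-benzofuran-6-ol | CC(C)[Si](C(C)C)(C(C)C)OC/C=C(\C)[C@H]1C=C2C(C)(C)C[C@H](O)C[C@@]2(C)O1 | intermediate
15 | (2R,6R,7aR)-4,4,7a-trimethyl-2-{(2E)-4-[(triisopropylsilyl)oxy]but-2-en-2-yl}-2,4,5,6,7,7a-hexahydro-1-benzofuran-6-yl benzoate | CC(C)[Si](C(C)C)(C(C)C)OC/C=C(\C)[C@H]1C=C2C(C)(C)C[C@@H](OC(=O)c3ccccc3)C[C@@]2(C)O1 | intermediate
16 | (2R,6R,7aR)-2-[(2E)-4-hydroxybut-2-en-2-yl]-4,4,7a-trimethyl-2,4,5,6,7,7a-hexahydro-1-benzofuran-6-yl benzoate | OC/C=C(\C)[C@H]1C=C2C(C)(C)C[C@@H](OC(=O)c3ccccc3)C[C@@]2(C)O1 | intermediate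
17 | (2R,6R,7aR)-2-[(2E)-4-bromobut-2-en-2-yl]-4,4,7a-trimethyl-2,4,5,6,7,7a-hexahydro-1-benzofuran-6-yl benzoate (not isolated) | BrC/C=C(\C)[C@H]1C=C2C(C)(C)C[C@@H](OC(=O)c3ccccc3)C[C@@]2(C)O1 | intermediate
18 | {(2E)-3-[(2R,6R,7aR)-6-(benzoyloxy)-4,4,7a-trimethyl-2,4,5,6,7,7a-hexahydro-1-benzofuran-2-yl]but-2-en-1-yl}triphenylphosphonium bromide | c1ccccc1[P+](c1ccccc1)(c1ccccc1)C/C=C(\C)[C@H]1C=C2C(C)(C)C[C@@H](OC(=O)c3ccccc3)C[C@@]2(C)O1.[Br-] | intermediate
19 | (2E,4E,6E)-2,7-dimethylocta-2,4,6-trienedial | O=C/C(C)=C/C=C/C=C(C)/C=O | starting material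
20 | ethyl (2E)-4-(diethoxyphosphoryl)-2-methylbut-2-enoate | CCOC(=O)/C(C)=C/CP(=O)(OCC)OCC | starting material
21 | ethyl (2E,4E,6E,8E,10E)-2,6,11-trimethyl-12-oxododeca-2,4,6,8,10-pentaenoate | CCOC(=O)/C(C)=C/C=C/C(C)=C/C=C/C=C(C)/C=O | intermediate
22 | ethyl (2E,4E,6E,8E,10E,12E,14E)-15-[(2R,6R,7aR)-6-(benzoyloxy)-4,4,7a-trimethyl-2,4,5,6,7,7a-hexahydro-1-benzofuran-2-yl]-2,6,11-trimethylhexadeca-2,4,6,8,10,12,14-heptaenoate | CCOC(=O)/C(C)=C/C=C/C(C)=C/C=C/C=C(C)/C=C/C=C(\C)[C@H]1C=C2C(C)(C)C[C@@H](OC(=O)c3ccccc3)C[C@@]2(C)O1 | intermediate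
23 | (2R,6R,7aR)-2-[(2E,4E,6E,8E,10E,12E,14E)-16-hydroxy-6,11,15-trimethylhexadeca-2,4,6,8,10,12,14-heptaen-2-yl]-4,4,7a-trimethyl-2,4,5,6,7,7a-hexahydro-1-benzofuran-6-ol | OC/C(C)=C/C=C/C(C)=C/C=C/C=C(C)/C=C/C=C(\C)[C@H]1C=C2C(C)(C)C[C@@H](O)C[C@@]2(C)O1 | intermediate
24 | (2E,4E,6E,8E,10E,12E,14E)-15-[(2R,6R,7aR)-6-hydroxy-4,4,7a-trimethyl-2,4,5,6,7,7a-hexahydro-1-benzofuran-2-yl]-2,6,11-trimethylhexadeca-2,4,6,8,10,12,14-heptaenal; (3R,5R,8R)-5,8-epoxy-3-hydroxy-5,8-dihydro-8'-apo-β-caroten-8'-al | C\C(C=O)=C/C=C/C(C)=C/C=C/C=C(C)/C=C/C=C(\C)[C@H]1C=C2C(C)(C)C[C@@H](O)C[C@@]2(C)O1 | target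

## Step count and risks

Total step count: 16. Longest linear sequence: 15 (steps 1 to 12 and 14 to 16); step 13 is a one-step side branch.

**Step 7 (key step).**
- What may go wrong: weak discrimination between the two diene faces, because C8 lies 1,3 to C5 across a nearly planar forming ring and its H and C9 differ only in their contact with the inside methyl group. If the cycloaddition is slower than estimated, the [3,3]-sigmatropic shift of the dienyl ether would consume 11; pressure and low temperature are chosen against this.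
- Fallback: C5 is corrected under thermodynamic control instead of kinetic face control. The detour sets out from 12 obtained as a mixture with the (2R,7aS)-cycloadduct F1. Hydrolysis as in step 8 gives 13 and the epimeric ketone F2, which are separated. F2 is a β-alkoxy ketone; 1,8-diazabicyclo[5.4.0]undec-7-ene in THF should open it by E1cB elimination to the (Z)-hydroxy dienone F3, whose C8 hydroxyl re-adds to C5 from either face (oxa-Michael addition). The mixture of 13 and F2 is separated again and F2 recycled; the detour rejoins the route at 13.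
- If the cycloaddition itself is lost to sigmatropic shifts, the head group would have to come through A2 of Alternative 1.

**Step 2.**
- What may go wrong: erosion of enantioselectivity by uncatalysed addition of the zinc alkynylide to the electron-poor aldehyde, or slow turnover because the ester competes for zinc.
- Fallback: C8 is set by reduction instead of by C–C bond formation. Starting from 2 and 3, the lithium acetylide of 2 (n-BuLi, THF, −78 °C) adds to the formyl group of 3 to give the racemic carbinol F4. MnO2 oxidises it to the ynone F5. Corey–Bakshi–Shibata reduction ((S)-2-methyl-CBS-oxazaborolidine, catecholborane, −78 °C, the linear alkynyl group acting as the smaller substituent) should return the route at 4.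

**Step 5.**
- What may go wrong: slow addition of the hindered secondary alcohol to the β-methyl ynone, so that phosphine-induced oligomerisation of 8 or addition at its γ-carbon takes over.
- Fallback: addition–elimination replaces conjugate addition. Starting from 7, the potassium alkoxide (KN(SiMe3)2, THF, −78 °C) displaces chloride from (3E)-4-chloropent-3-en-2-one and returns the route at 9; no compound outside the list is made (F0).

**Step 10.**
- What may go wrong: E2 elimination of the activated axial alcohol toward C2 or C4, or failure to form the alkoxyphosphonium ion at the hindered axial oxygen.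
- Fallback: the equatorial alcohol is made directly under thermodynamic control. Starting from ketone 13, single-electron reduction with SmI2 (samarium diiodide, divalent samarium), H2O and Et3N in THF should give the equatorial (2R,6R,7aR)-alcohol F6. Benzoylation (PhCOCl, pyridine) returns the route at 15.

**Step 14.**
- What may go wrong: vinylogous β-elimination of O1 from the allylic ylide, whose carbanion is delocalised onto C9 next to the C8–O1 bond; this would open the dihydrofuran. The same delocalisation can scramble the C9=C10 geometry.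
- Fallback: the polarity of the coupling is reversed. Starting from 16 and 21, MnO2 oxidises 16 to the enal F7. NaBH4 (EtOH, −20 °C) reduces the formyl group of 21 to the hydroxy ester F8, and PPh3·HBr in MeOH converts it into the chain phosphonium bromide F9. Wittig reaction of F9 with F7 under the epoxide conditions of step 14 forms the same C11=C12 bond and returns the route at 22.

## Further compounds

F1 | step 7 | tert-butyl(dimethyl){[(2R,7aS)-4,4,7a-trimethyl-2-{(2E)-4-[(triisopropylsilyl)oxy]but-2-en-2-yl}-2,4,5,7a-tetrahydro-1-benzofuran-6-yl]oxy}silane | CC(C)[Si](C(C)C)(C(C)C)OC/C=C(\C)[C@H]1C=C2C(C)(C)CC(O[Si](C)(C)C(C)(C)C)=C[C@]2(C)O1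
F2 | step 7 | (2R,7aS)-4,4,7a-trimethyl-2-{(2E)-4-[(triisopropylsilyl)oxy]but-2-en-2-yl}-4,5,7,7a-tetrahydro-1-benzofuran-6(2H)-one | CC(C)[Si](C(C)C)(C(C)C)OC/C=C(\C)[C@H]1C=C2C(C)(C)CC(=O)C[C@]2(C)O1
F3 | step 7 | (4Z)-4-{(2R,3E)-2-hydroxy-3-methyl-5-[(triisopropylsilyl)oxy]pent-3-en-1-ylidene}-3,5,5-trimethylcyclohex-2-en-1-one | CC(C)[Si](C(C)C)(C(C)C)OC/C=C(\C)[C@H](O)/C=C1\C(C)=CC(=O)CC1(C)C
F4 | step 2 | ethyl (2E)-4-hydroxy-3,7-dimethyl-7-(tetrahydro-2H-pyran-2-yloxy)oct-2-en-5-ynoate, racemic at C4 | CCOC(=O)/C=C(\C)C(O)C#CC(C)(C)OC1CCCCO1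
F5 | step 2 | ethyl (2E)-3,7-dimethyl-4-oxo-7-(tetrahydro-2H-pyran-2-yloxy)oct-2-en-5-ynoate | CCOC(=O)/C=C(\C)C(=O)C#CC(C)(C)OC1CCCCO1
F0 | step 5 | none | none
F6 | step 10 | (2R,6R,7aR)-4,4,7a-trimethyl-2-{(2E)-4-[(triisopropylsilyl)oxy]but-2-en-2-yl}-2,4,5,6,7,7a-hexahydro-1-benzofuran-6-ol | CC(C)[Si](C(C)C)(C(C)C)OC/C=C(\C)[C@H]1C=C2C(C)(C)C[C@@H](O)C[C@@]2(C)O1
F7 | step 14 | (2R,6R,7aR)-4,4,7a-trimethyl-2-[(2E)-4-oxobut-2-en-2-yl]-2,4,5,6,7,7a-hexahydro-1-benzofuran-6-yl benzoate | O=C/C=C(\C)[C@H]1C=C2C(C)(C)C[C@@H](OC(=O)c3ccccc3)C[C@@]2(C)O1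
F8 | step 14 | ethyl (2E,4E,6E,8E,10E)-12-hydroxy-2,6,11-trimethyldodeca-2,4,6,8,10-pentaenoate | CCOC(=O)/C(C)=C/C=C/C(C)=C/C=C/C=C(C)/CO
F9 | step 14 | [(2E,4E,6E,8E,10E)-12-ethoxy-2,7,11-trimethyl-12-oxododeca-2,4,6,8,10-pentaen-1-yl]triphenylphosphonium bromide | CCOC(=O)/C(C)=C/C=C/C(C)=C/C=C/C=C(C)/C[P+](c1ccccc1)(c1ccccc1)c1ccccc1.[Br-]
A1 | alternative 1 | (2E)-5-[(2R,4R)-4-acetoxy-2-hydroxy-2,6,6-trimethylcyclohexylidene]-3-methylpenta-2,4-dien-1-yl acetate, allene axis (aS) | CC(=O)OC/C=C(C)/[CH]=[C@]=C1C(C)(C)C[C@@H](OC(C)=O)C[C@@]1(C)O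
A2 | alternative 1 | (2E)-3-[(2R,6R,7aR)-6-acetoxy-4,4,7a-trimethyl-2,4,5,6,7,7a-hexahydro-1-benzofuran-2-yl]but-2-en-1-yl acetate | CC(=O)OC/C=C(\C)[C@H]1C=C2C(C)(C)C[C@@H](OC(C)=O)C[C@@]2(C)O1
A3 | alternative 2 | ethyl (4R,6S)-6-[(tert-butyldimethylsilyl)oxy]-4-hydroxy-4,8-dimethylnon-7-en-2-ynoate | CC(C)=C[C@@H](O[Si](C)(C)C(C)(C)C)C[C@@](C)(O)C#CC(=O)OCC
A4 | alternative 2 | (6R,7aR)-6-[(tert-butyldimethylsilyl)oxy]-4,4,7a-trimethyl-5,6,7,7a-tetrahydro-1-benzofuran-2(4H)-one | O=C1C=C2C(C)(C)C[C@@H](O[Si](C)(C)C(C)(C)C)C[C@@]2(C)O1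
A5 | alternative 3 | ethyl (2E)-3-[(2S,3S)-3-{(4S)-4-[(tert-butyldimethylsilyl)oxy]-2,6,6-trimethylcyclohex-1-en-1-yl}oxiran-2-yl]but-2-enoate | CCOC(=O)/C=C(\C)[C@@H]1O[C@H]1C1=C(C)C[C@H](O[Si](C)(C)C(C)(C)C)CC1(C)C
A6 | alternative 3 | ethyl (2E)-3-[(2R,6R,7aR)-6-[(tert-butyldimethylsilyl)oxy]-4,4,7a-trimethyl-2,4,5,6,7,7a-hexahydro-1-benzofuran-2-yl]but-2-enoate | CCOC(=O)/C=C(\C)[C@H]1C=C2C(C)(C)C[C@@H](O[Si](C)(C)C(C)(C)C)C[C@@]2(C)O1
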